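**Retrosynthetic overview**

1. Feature: on the central benzene (ring A; C1 bears the methide carbon, C2 an aryl group) the ortho pair C5–CH2OH / C6–C≡C–Ar is read as an aryl-opened phthalide. The lactone CH2 is the C5 CH2OH and the lactone carbonyl carbon is the alkyne carbon bound to C6.
2. Selaginellin ⇐ triarylcarbinol 19 (one acid step: MOM and TBS off, dehydration to the quinone methide) ⇐ aryl bromide 15 + benzophenone 17 (Br–Li exchange at C1, 1,2-addition).
3. Diarylalkyne 15 ⇐ diaryl ketone 9 + trimethylsilyldiazomethane (one-carbon insertion, 1,2-aryl shift of an alkylidene carbene).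
4. Ketone 9 ⇐ phthalide 5 + aryl Grignard (mono-addition, silylation); 5 ⇐ acid 3 + CH2Br2 (Pd C–H alkylation/lactonisation) ⇐ 2-bromo-3-iodobenzoic acid + arylboronic acid (Suzuki at C–I).
5. Rings: all six-membered carbocycles are bought; the only ring closed is the lactone of 5 (step 2), reopened in step 3; the cyclohexadienone arises from a phenol ring in the last step.

Key step: step 5

Remark on stereochemistry: the target SMILES holds no stereocentre and no stereodescriptor, so the compound is made as the constitution given and no stereocontrol is needed.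
Remark on protecting groups: the phenols are carried as methoxymethyl (MOM) ethers, not methyl ethers, so that one mild acid step frees the three phenols and the CH2OH and forms the quinone methide. A boron-halide demethylation would endanger the benzylic alcohol, the alkyne and the triarylmethyl cation. Compounds 2, 6 and 16 are assumed to be purchasable.

**Route**

Step 1
Reactants: 1 2-bromo-3-iodobenzoic acid; 2 4-(methoxymethoxy)phenylboronic acid
Product: 3 2-bromo-3-[4-(methoxymethoxy)phenyl]benzoic acid
Conditions: Pd(PPh3)4 (cat.), Na2CO3, 1,4-dioxane/H2O, 80 °C; then aq. citric acid to pH 4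
Reagents that add atoms: none
Why: Suzuki–Miyaura coupling, in which oxidative addition at C–I is far faster than at the C–Br bond flanked by two ortho substituents, so only the iodide should couple while the carboxylate and the MOM ether tolerate aqueous carbonate.

Step 2
Reactants: 3 2-bromo-3-[4-(methoxymethoxy)phenyl]benzoic acid
Product: 5 7-bromo-6-[4-(methoxymethoxy)phenyl]isobenzofuran-1(3H)-one, via bromomethyl benzoate 4 (not isolated)
Conditions: Pd(OAc)2 (10 mol%), K2HPO4, CH2Br2 (solvent), 140 °C, sealed tube
Reagents that add atoms: dibromomethane, BrCBr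
Why: Carboxylate-directed Pd(II)/Pd(IV) ortho C–H alkylation with CH2Br2 followed by intramolecular SN2 lactonisation; C6–H is the only ortho C–H, and the phosphine-free Pd(II) cycle should leave the C–Br bond and the buffered MOM ether untouched.

Step 3
Reactants: 5 7-bromo-6-[4-(methoxymethoxy)phenyl]isobenzofuran-1(3H)-one; 6 1-bromo-4-(methoxymethoxy)benzene
Product: 8 [2-bromo-6-(hydroxymethyl)-3-[4-(methoxymethoxy)phenyl]phenyl][4-(methoxymethoxy)phenyl]methanone, via arylmagnesium bromide 7 (not isolated)
Conditions: 6, Mg, THF, 40 °C; then 5, THF, −40 → 0 °C; H2O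
Reagents that add atoms: none
Why: Grignard mono-addition to a lactone, in which the magnesium hemiketalate persists at low temperature and the ketone it releases is shielded by the ortho Br and CH2O groups against a second addition, while an arylmagnesium bromide does not exchange with the aryl bromide.

Step 4
Reactants: 8 [2-bromo-6-(hydroxymethyl)-3-[4-(methoxymethoxy)phenyl]phenyl][4-(methoxymethoxy)phenyl]methanone
Product: 9 [2-bromo-6-[(tert-butyldimethylsilyloxy)methyl]-3-[4-(methoxymethoxy)phenyl]phenyl][4-(methoxymethoxy)phenyl]methanone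
Conditions: TBSCl, imidazole, DMF, 0 °C → rt
Reagents that add atoms: tert-butyldimethylsilyl chloride, CC(C)(C)[Si](C)(C)Cl
Why: Imidazole-mediated silylation of the primary alcohol, which should trap the open keto-alcohol form because the hindered tertiary lactol hydroxyl of the ring tautomer silylates far more slowly.

Step 5
Reactants: 9 [2-bromo-6-[(tert-butyldimethylsilyloxy)methyl]-3-[4-(methoxymethoxy)phenyl]phenyl][4-(methoxymethoxy)phenyl]methanone; 10 trimethylsilyldiazomethane
Product: 15 [3-bromo-4-[4-(methoxymethoxy)phenyl]-2-[[4-(methoxymethoxy)phenyl]ethynyl]benzyloxy](tert-butyl)dimethylsilane, via lithiated trimethylsilyldiazomethane 11 (not isolated), via diazo alkoxide adduct 12 (not isolated), via diazoalkene 13 (not isolated), via alkylidene carbene 14 (not isolated)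
Conditions: 10, LDA, THF, −78 °C; then 9, −78 °C → rt; H2O
Reagents that add atoms: none
Why: Colvin rearrangement: the lithiated diazo compound 11 adds to the diaryl ketone to give alkoxide 12, Peterson-type loss of lithium trimethylsilanolate gives diazoalkene 13, and loss of N2 gives alkylidene carbene 14, which undergoes a Fritsch–Buttenberg–Wiechell 1,2-aryl shift, so that the bond from the former ketone carbon to the new carbon and the bond from the new carbon to the migrating aryl ring are both formed. The closest known reaction type is the conversion of benzophenones into diarylalkynes with lithiated trimethylsilyldiazomethane. No ring is closed and no stereocentre is formed. Either aryl group (the 4-MOM-oxyphenyl ring or ring A) gives the same alkyne on migration, so the step needs only chemoselectivity: the aryl shift must outrun 1,5 C–H insertion into the neighbouring CH2OSi group and ylide formation at the ether oxygen or the bromine, which the high migratory aptitude of an electron-rich 4-alkoxyphenyl group on a diaryl alkylidene carbene should secure. The stabilised diazo anion should not exchange with the aryl bromide, and its small linear shape should let it reach the carbonyl that the two ortho substituents twist out of the plane of ring A.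

Step 6
Reactants: 16 4,4'-dihydroxybenzophenone
Product: 17 bis[4-(methoxymethoxy)phenyl]methanone
Conditions: MOMCl, i-Pr2NEt, CH2Cl2, 0 °C → rt
Reagents that add atoms: chloromethyl methyl ether, COCCl
Why: O-alkylation of the two acidic phenols with an α-chloro ether (Williamson-type acetal formation), a routine protection that the diaryl ketone tolerates.

Step 7
Reactants: 15 [3-bromo-4-[4-(methoxymethoxy)phenyl]-2-[[4-(methoxymethoxy)phenyl]ethynyl]benzyloxy](tert-butyl)dimethylsilane; 17 bis[4-(methoxymethoxy)phenyl]methanone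
Product: 19 [3-[(tert-butyldimethylsilyloxy)methyl]-6-[4-(methoxymethoxy)phenyl]-2-[[4-(methoxymethoxy)phenyl]ethynyl]phenyl]bis[4-(methoxymethoxy)phenyl]methanol, via aryllithium 18 (not isolated)
Conditions: t-BuLi (2 equiv), THF, −78 °C; then 17, −78 → −20 °C; H2O
Reagents that add atoms: none
Why: Bromine–lithium exchange followed by 1,2-addition of the aryllithium to a non-enolisable diaryl ketone; exchange at −78 °C should be faster than MOM-directed lithiation or attack on the alkyne, and the cold quench should keep the tertiary alkoxide from cyclising onto the ortho alkyne.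

Step 8
Reactants: 19 [3-[(tert-butyldimethylsilyloxy)methyl]-6-[4-(methoxymethoxy)phenyl]-2-[[4-(methoxymethoxy)phenyl]ethynyl]phenyl]bis[4-(methoxymethoxy)phenyl]methanol
Product: 21 selaginellin, via deprotected triarylmethanol 20 (not isolated)
Conditions: 3 M aq. HCl, THF/i-PrOH, 40 °C; then aq. NaHCO3 to pH 7
Reagents that add atoms: none
Why: Acid hydrolysis of the four MOM acetals and the silyl ether, with ionisation of the triarylmethanol to a cation stabilised by two 4-oxygenated rings that loses a phenolic proton on neutralisation to give the quinone methide (fuchsone-type dehydration); the mild acid should avoid Friedel–Crafts closure onto the C2 aryl ring.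

**Compound list**

1 | 2-bromo-3-iodobenzoic acid | OC(=O)c1cccc(I)c1Br | starting material
2 | 4-(methoxymethoxy)phenylboronic acid | COCOc1ccc(cc1)B(O)O | starting material
3 | 2-bromo-3-[4-(methoxymethoxy)phenyl]benzoic acid | OC(=O)c1cccc(-c2ccc(OCOC)cc2)c1Br | intermediate
4 | potassium 2-bromo-6-(bromomethyl)-3-[4-(methoxymethoxy)phenyl]benzoate | [K+].[O-]C(=O)c1c(CBr)ccc(-c2ccc(OCOC)cc2)c1Br | intermediate (not isolated)
5 | 7-bromo-6-[4-(methoxymethoxy)phenyl]isobenzofuran-1(3H)-one | O=C1OCc2ccc(-c3ccc(OCOC)cc3)c(Br)c21 | intermediate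
6 | 1-bromo-4-(methoxymethoxy)benzene | COCOc1ccc(Br)cc1 | starting material
7 | 4-(methoxymethoxy)phenylmagnesium bromide | COCOc1ccc(cc1)[Mg]Br | intermediate (not isolated)
8 | [2-bromo-6-(hydroxymethyl)-3-[4-(methoxymethoxy)phenyl]phenyl][4-(methoxymethoxy)phenyl]methanone | COCOc1ccc(cc1)C(=O)c1c(CO)ccc(-c2ccc(OCOC)cc2)c1Br | intermediate
9 | [2-bromo-6-[(tert-butyldimethylsilyloxy)methyl]-3-[4-(methoxymethoxy)phenyl]phenyl][4-(methoxymethoxy)phenyl]methanone | COCOc1ccc(cc1)C(=O)c1c(CO[Si](C)(C)C(C)(C)C)ccc(-c2ccc(OCOC)cc2)c1Br | intermediate (key-step precursor)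
10 | trimethylsilyldiazomethane | C[Si](C)(C)C=[N+]=[N-] | starting material
11 | lithio(trimethylsilyl)diazomethane | [Li]C(=[N+]=[N-])[Si](C)(C)C | intermediate (not isolated)
12 | lithium alkoxide from addition of 11 to the carbonyl group of 9 | [Li+].[O-]C(C(=[N+]=[N-])[Si](C)(C)C)(c1ccc(OCOC)cc1)c1c(CO[Si](C)(C)C(C)(C)C)ccc(-c2ccc(OCOC)cc2)c1Br | intermediate (not isolated)
13 | 1-diazo-2,2-diarylethene from 12 by loss of silanolate | [N-]=[N+]=C=C(c1ccc(OCOC)cc1)c1c(CO[Si](C)(C)C(C)(C)C)ccc(-c2ccc(OCOC)cc2)c1Br | intermediate (not isolated)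
14 | 2,2-diarylvinylidene (alkylidene carbene) from 13 by loss of N2 | [C]=C(c1ccc(OCOC)cc1)c1c(CO[Si](C)(C)C(C)(C)C)ccc(-c2ccc(OCOC)cc2)c1Br | intermediate (not isolated)
15 | [3-bromo-4-[4-(methoxymethoxy)phenyl]-2-[[4-(methoxymethoxy)phenyl]ethynyl]benzyloxy](tert-butyl)dimethylsilane | COCOc1ccc(cc1)C#Cc1c(CO[Si](C)(C)C(C)(C)C)ccc(-c2ccc(OCOC)cc2)c1Br | intermediate (key-step product)
16 | 4,4'-dihydroxybenzophenone | O=C(c1ccc(O)cc1)c1ccc(O)cc1 | starting material
17 | bis[4-(methoxymethoxy)phenyl]methanone | COCOc1ccc(cc1)C(=O)c1ccc(OCOC)cc1 | intermediate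
18 | aryllithium from 15 (Li in place of Br) | COCOc1ccc(cc1)C#Cc1c(CO[Si](C)(C)C(C)(C)C)ccc(-c2ccc(OCOC)cc2)c1[Li] | intermediate (not isolated)
19 | [3-[(tert-butyldimethylsilyloxy)methyl]-6-[4-(methoxymethoxy)phenyl]-2-[[4-(methoxymethoxy)phenyl]ethynyl]phenyl]bis[4-(methoxymethoxy)phenyl]methanol | COCOc1ccc(cc1)C#Cc1c(CO[Si](C)(C)C(C)(C)C)ccc(-c2ccc(OCOC)cc2)c1C(O)(c1ccc(OCOC)cc1)c1ccc(OCOC)cc1 | intermediate
20 | [3-(hydroxymethyl)-6-(4-hydroxyphenyl)-2-[(4-hydroxyphenyl)ethynyl]phenyl]bis(4-hydroxyphenyl)methanol | Oc1ccc(cc1)C#Cc1c(CO)ccc(-c2ccc(O)cc2)c1C(O)(c1ccc(O)cc1)c1ccc(O)cc1 | intermediate (not isolated)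
21 | selaginellin, 4-[[3-(hydroxymethyl)-6-(4-hydroxyphenyl)-2-[(4-hydroxyphenyl)ethynyl]phenyl](4-hydroxyphenyl)methylidene]cyclohexa-2,5-dien-1-one | O=C1C=CC(=C(c2ccc(O)cc2)c2c(-c3ccc(O)cc3)ccc(CO)c2C#Cc2ccc(O)cc2)C=C1 | target

**Step count and risks**

Total step count: 8. Longest linear sequence: 7 steps (steps 1, 2, 3, 4, 5, 7, 8); step 6 is a one-step side branch.

Steps most likely to fail:

1. Step 5 (key step). The diazo anion may add too slowly to the carbonyl shielded by two ortho groups, or the carbene may be diverted into C–H insertion at the neighbouring CH2OSi group before the aryl shift. The fallback sets out from 5 and returns at 15, keeping the lactone carbon as the alkyne carbon but replacing the aryl shift by a hydrogen shift and a cross-coupling. Reduction of 5 with DIBAL-H (CH2Cl2, −78 °C) should give the lactol 7-bromo-6-[4-(methoxymethoxy)phenyl]-1,3-dihydroisobenzofuran-1-ol F1. Its open hydroxy-aldehyde form should react with the Ohira–Bestmann reagent (K2CO3, MeOH) to give the terminal alkyne [3-bromo-2-ethynyl-4-[4-(methoxymethoxy)phenyl]phenyl]methanol F2. Silylation (TBSCl, imidazole) should give [3-bromo-2-ethynyl-4-[4-(methoxymethoxy)phenyl]benzyloxy](tert-butyl)dimethylsilane F3. Sonogashira coupling of F3 with purchased 1-iodo-4-(methoxymethoxy)benzene (PdCl2(PPh3)2, CuI, Et3N, rt), where the iodide reacts well before the hindered aryl bromide, should give 15.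

2. Step 2. At 140 °C the palladium may insert into the C–Br bond, the ortho-substituted acid may lose CO2, or the MOM ether may be cleaved by the hydrogen bromide formed. The fallback sets out from 3 and returns at 5, replacing catalytic C–H activation by a stoichiometric directed metalation. Esterification of 3 (Boc2O, DMAP, t-BuOH) should give tert-butyl 2-bromo-3-[4-(methoxymethoxy)phenyl]benzoate F4. Ester-directed ortho-magnesiation at the only position ortho to the ester (TMP2Mg·2LiCl, THF, 0 °C; a magnesium amide does not exchange with the bromide) and quench with DMF should give tert-butyl 2-bromo-6-formyl-3-[4-(methoxymethoxy)phenyl]benzoate F5. Reduction with NaBH4 in MeOH should give tert-butyl 2-bromo-6-(hydroxymethyl)-3-[4-(methoxymethoxy)phenyl]benzoate F6, which should close to 5 with catalytic NaOMe.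

3. Step 7. The aryllithium, flanked by an aryl and an alkynyl group, may add too slowly to the electron-rich benzophenone and be lost to protonation or electron transfer, or the alkoxide may cyclise onto the alkyne on warming. The fallback sets out from 15 and returns at 19, building the carbinol in two additions so that the hindered nucleophile meets an aldehyde and the hindered ketone meets a small nucleophile. Aryllithium 18 (from 15, t-BuLi, −78 °C) trapped with purchased 4-(methoxymethoxy)benzaldehyde should give racemic [3-[(tert-butyldimethylsilyloxy)methyl]-6-[4-(methoxymethoxy)phenyl]-2-[[4-(methoxymethoxy)phenyl]ethynyl]phenyl][4-(methoxymethoxy)phenyl]methanol F7. Dess–Martin oxidation should give [3-[(tert-butyldimethylsilyloxy)methyl]-6-[4-(methoxymethoxy)phenyl]-2-[[4-(methoxymethoxy)phenyl]ethynyl]phenyl][4-(methoxymethoxy)phenyl]methanone F8. Addition of Grignard reagent 7 to F8 (THF, 0 °C) should give 19.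

**Further compounds**

F1 | step 5 | 7-bromo-6-[4-(methoxymethoxy)phenyl]-1,3-dihydroisobenzofuran-1-ol | OC1OCc2ccc(-c3ccc(OCOC)cc3)c(Br)c21
F2 | step 5 | [3-bromo-2-ethynyl-4-[4-(methoxymethoxy)phenyl]phenyl]methanol | C#Cc1c(CO)ccc(-c2ccc(OCOC)cc2)c1Br
F3 | step 5 | [3-bromo-2-ethynyl-4-[4-(methoxymethoxy)phenyl]benzyloxy](tert-butyl)dimethylsilane | C#Cc1c(CO[Si](C)(C)C(C)(C)C)ccc(-c2ccc(OCOC)cc2)c1Br
F4 | step 2 | tert-butyl 2-bromo-3-[4-(methoxymethoxy)phenyl]benzoate | CC(C)(C)OC(=O)c1cccc(-c2ccc(OCOC)cc2)c1Br
F5 | step 2 | tert-butyl 2-bromo-6-formyl-3-[4-(methoxymethoxy)phenyl]benzoate | CC(C)(C)OC(=O)c1c(C=O)ccc(-c2ccc(OCOC)cc2)c1Br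
F6 | step 2 | tert-butyl 2-bromo-6-(hydroxymethyl)-3-[4-(methoxymethoxy)phenyl]benzoate | CC(C)(C)OC(=O)c1c(CO)ccc(-c2ccc(OCOC)cc2)c1Br
F7 | step 7 | [3-[(tert-butyldimethylsilyloxy)methyl]-6-[4-(methoxymethoxy)phenyl]-2-[[4-(methoxymethoxy)phenyl]ethynyl]phenyl][4-(methoxymethoxy)phenyl]methanol (racemic) | COCOc1ccc(cc1)C#Cc1c(CO[Si](C)(C)C(C)(C)C)ccc(-c2ccc(OCOC)cc2)c1C(O)c1ccc(OCOC)cc1
F8 | step 7 | [3-[(tert-butyldimethylsilyloxy)methyl]-6-[4-(methoxymethoxy)phenyl]-2-[[4-(methoxymethoxy)phenyl]ethynyl]phenyl][4-(methoxymethoxy)phenyl]methanone | COCOc1ccc(cc1)C#Cc1c(CO[Si](C)(C)C(C)(C)C)ccc(-c2ccc(OCOC)cc2)c1C(=O)c1ccc(OCOC)cc1
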